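**Plan**

- Feature: in the target ring (C1 C=O, C2=C3, C4 CH–OMe, C5 CH2, C6 quaternary), C6 carries an allyl group and the chain C7 (CH–CH3)–C8 (CH–OH)–aryl. This is the imprint of a propenylbenzene β-carbon (C7) bonded to the allyl-bearing para carbon of a 4-allyl-2-methoxyphenol, whose arene is the carbocycle and whose methoxy group is the C4–OMe.
- Retrosynthesis: C1=O and C8–OH are tied together as a cyclic vinylogous ester (C1–O–C8, carbonyl at C3). Removing H from C4/C5 and cutting C1–O leads back to a 4,4-disubstituted 2-methoxycyclohexadienone. That dienone is cut at C6–C7 and C8–O into eugenol, (E)-methylisoeugenol and water.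
- Forward: one three-component dearomative coupling joins the chain (no ring forms; the six-membered ring is eugenol's). A temporary tetrahydrofuran ring (O–C1) then closes by oxa-Michael addition and is dehydrogenated, C4=C5 is reduced, and hydride reduction followed by acid hydrolysis reopens the ether while moving the carbonyl from C3 to C1.
- Stereochemistry: C6, C7 and C8 arise in the coupling. The absolute sense and the C6/C7 pairing are to come from a chiral aryl-λ3-iodane; the syn C7/C8 pair from the E-alkene and anti addition of water. C4 is set by equilibration in the rigid bicyclic vinylogous ester, where the methoxy group takes the pseudo-equatorial site trans to the pseudo-axial allyl group.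

Key step: step 1

Assumption: the sense of induction of the chiral iodane cannot be derived with certainty; the (R,R)-reagent is written, and its enantiomer would be used if the first experiment showed the opposite sense.
Remark: water is numbered (3) because it is one of the three components of the coupling.

**Route**

Step 1
Reactants: 1 eugenol; 2 (E)-methylisoeugenol; 3 water
Product: 4 (4R)-4-allyl-4-[(1S,2R)-1-(3,4-dimethoxyphenyl)-1-hydroxypropan-2-yl]-2-methoxycyclohexa-2,5-dien-1-one
Conditions: (R,R)-ArI(OAc)2 [trivalent iodine; Ar = 2,6-bis{(1R)-1-(mesitylcarbamoyl)ethoxy}phenyl] (1.1 equiv, slow addition), 2 (3 equiv), H2O (10 equiv), CH2Cl2/(CF3)2CHOH 4:1, −40 °C; aq. NaHCO3/Na2S2O3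
Reagents that add atoms: water (3), O
Why: Proposed new method: ligand exchange of 1 at trivalent iodine and departure of ArI give the 4-allyl-2-methoxyphenoxonium ion (free or still iodine-bound), whose allyl-bearing para carbon (future C6) is attacked by the β-carbon of 2 (future C7), and the resulting 3,4-dimethoxybenzyl cation (future C8) is trapped by water, so that C6–C7 and C8–O form and no ring closes. The closest known reaction types are the racemic oxidative or acid-promoted couplings of alkoxyphenol-derived cations with propenylarenes, which end in ring closure, and the dearomatising para-allylation of 4-alkylphenols with allylsilanes under PhI(OAc)2 in fluoroalcohol. C7 and C8 are controlled by the E geometry of 2 together with anti addition: water should enter the benzylic cation on the face opposite the bulky cyclohexadienone substituent (Felkin-type), which gives the syn C7/C8 pair. C6 and the absolute sense are to be controlled by the C2-symmetric lactamide arms of the iodane, which sit next to the phenoxy oxygen and its neighbouring methoxy group and are expected to screen one face and one arm of the ring, so that the alkene comes in from the open face with its aryl end over the unsubstituted arm. The step needs para over ortho attack and carbon over oxygen attack: the para carbon bears the largest LUMO coefficient of the phenoxonium ion and cannot rearomatise once alkylated, and an excess of the electron-rich alkene with only a few equivalents of water in weakly nucleophilic (CF3)2CHOH should favour the alkene as first nucleophile.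

Step 2
Reactants: 4 (4R)-4-allyl-4-[(1S,2R)-1-(3,4-dimethoxyphenyl)-1-hydroxypropan-2-yl]-2-methoxycyclohexa-2,5-dien-1-one
Product: 5 (2S,3R,3aR,7aS)-3a-allyl-2-(3,4-dimethoxyphenyl)-5-methoxy-3-methyl-3,3a,7,7a-tetrahydro-1-benzofuran-6(2H)-one
Conditions: t-BuOK (0.1 equiv), THF, −20 to 0 °C; AcOH quench
Reagents that add atoms: none
Why: Intramolecular 5-exo-trig oxa-Michael addition under reversible base catalysis, in which the C8 alkoxide adds to C1 of the unsubstituted enone arm because C5 of the other arm is the electron-rich terminus of the C4 enol ether; the five-membered ring can only be cis-fused, so the oxygen enters C1 on the face of C6 that carries C7 and the new C1 stereocentre is fixed by the ring (any 5 already formed from 4 during step 1 or on silica simply joins the material).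

Step 3
Reactants: 5 (2S,3R,3aR,7aS)-3a-allyl-2-(3,4-dimethoxyphenyl)-5-methoxy-3-methyl-3,3a,7,7a-tetrahydro-1-benzofuran-6(2H)-one
Product: 7 (2S,3R,3aR)-3a-allyl-2-(3,4-dimethoxyphenyl)-5-methoxy-3-methyl-3,3a-dihydro-1-benzofuran-6(2H)-one, via trimethylsilyl dienol ether 6 (not isolated)
Conditions: TMSOTf, Et3N, CH2Cl2, 0 °C; then Pd(OAc)2 (1.05 equiv), MeCN, rt
Reagents that add atoms: none
Why: Saegusa–Ito dehydrogenation, in which the C3 ketone can be enolised only toward C2 (C4 is sp2) and the palladium enolate formed from 6 has H–C1 as its only β-hydrogen, so β-hydride elimination gives the C1=C2 bond of the cyclic vinylogous ester (the same type of conversion as tetrahydropyran-4-one to 2,3-dihydropyran-4-one) and the C1 stereocentre disappears.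

Step 4
Reactants: 7 (2S,3R,3aR)-3a-allyl-2-(3,4-dimethoxyphenyl)-5-methoxy-3-methyl-3,3a-dihydro-1-benzofuran-6(2H)-one
Product: 9 (2S,3R,3aS,5S)-3a-allyl-2-(3,4-dimethoxyphenyl)-5-methoxy-3-methyl-3,3a,4,5-tetrahydro-1-benzofuran-6(2H)-one, via C4 epimer 8 (not isolated)
Conditions: [(Ph3P)CuH]6 (5 mol %), PhMe2SiH (1.5 equiv), t-BuOH (2 equiv), toluene, rt; then t-BuOK (0.1 equiv), THF, 0 °C
Reagents that add atoms: none
Why: Copper hydride conjugate reduction should deliver hydride to C5, the β-carbon of the only enone arm whose β-position is not oxygen-substituted, and leave the terminal alkene alone; the C4 stereocentre is then placed under thermodynamic control by base equilibration of the α-methoxy ketone, and since the tetrahydrofuran ring forces C7 pseudo-equatorial and the allyl group pseudo-axial at C6, the methoxy group should settle pseudo-equatorial, trans to allyl and cis to C7, as in the target (kinetic epimer 8 is converted into 9).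

Step 5
Reactants: 9 (2S,3R,3aS,5S)-3a-allyl-2-(3,4-dimethoxyphenyl)-5-methoxy-3-methyl-3,3a,4,5-tetrahydro-1-benzofuran-6(2H)-one; 3 water (from the aqueous acid)
Product: 11 (4S,6S)-6-allyl-6-[(1S,2R)-1-(3,4-dimethoxyphenyl)-1-hydroxypropan-2-yl]-4-methoxycyclohex-2-en-1-one, via allylic alcohol 10 (not isolated)
Conditions: LiAlH4, Et2O, −20 °C; then 1 M HCl, THF, 0 °C
Reagents that add atoms: water (3), O
Why: Stork–Danheiser carbonyl transposition, in which hydride adds 1,2 to the vinylogous ester carbonyl at C3 to give 10, aqueous acid ionises the C3 hydroxyl with the help of the enol-ether oxygen, water adds at C1 and the hemiketal collapses to the C1 ketone with the C2=C3 double bond, while the C8–O bond stays intact and releases the C8 alcohol with retention; C4, C6, C7 and C8 are not touched.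

**Compound list**

1 | eugenol (4-allyl-2-methoxyphenol) | C=CCc1ccc(O)c(OC)c1 | starting material
2 | (E)-methylisoeugenol [(E)-1,2-dimethoxy-4-(prop-1-en-1-yl)benzene] | C/C=C/c1ccc(OC)c(OC)c1 | starting material
3 | water | O | starting material
4 | (4R)-4-allyl-4-[(1S,2R)-1-(3,4-dimethoxyphenyl)-1-hydroxypropan-2-yl]-2-methoxycyclohexa-2,5-dien-1-one | C=CC[C@@]1([C@@H](C)[C@H](O)c2ccc(OC)c(OC)c2)C=C(OC)C(=O)C=C1 | intermediate
5 | (2S,3R,3aR,7aS)-3a-allyl-2-(3,4-dimethoxyphenyl)-5-methoxy-3-methyl-3,3a,7,7a-tetrahydro-1-benzofuran-6(2H)-one (cis-fused; 2-aryl and 3-methyl cis to each other and trans to the 3a-allyl group) | C=CC[C@@]12C=C(OC)C(=O)C[C@@H]1O[C@H](c3ccc(OC)c(OC)c3)[C@@H]2C | intermediate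
6 | {[(2S,3R,3aR,7aS)-3a-allyl-2-(3,4-dimethoxyphenyl)-5-methoxy-3-methyl-2,3,3a,7a-tetrahydro-1-benzofuran-6-yl]oxy}trimethylsilane (not isolated) | C=CC[C@@]12C=C(OC)C(O[Si](C)(C)C)=C[C@@H]1O[C@H](c3ccc(OC)c(OC)c3)[C@@H]2C | intermediate
7 | (2S,3R,3aR)-3a-allyl-2-(3,4-dimethoxyphenyl)-5-methoxy-3-methyl-3,3a-dihydro-1-benzofuran-6(2H)-one | C=CC[C@@]12C=C(OC)C(=O)C=C1O[C@H](c3ccc(OC)c(OC)c3)[C@@H]2C | intermediate
8 | (2S,3R,3aS,5R)-3a-allyl-2-(3,4-dimethoxyphenyl)-5-methoxy-3-methyl-3,3a,4,5-tetrahydro-1-benzofuran-6(2H)-one (C4 epimer, methoxy cis to allyl; not isolated) | C=CC[C@@]12C[C@@H](OC)C(=O)C=C1O[C@H](c3ccc(OC)c(OC)c3)[C@@H]2C | intermediate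
9 | (2S,3R,3aS,5S)-3a-allyl-2-(3,4-dimethoxyphenyl)-5-methoxy-3-methyl-3,3a,4,5-tetrahydro-1-benzofuran-6(2H)-one (methoxy trans to allyl) | C=CC[C@@]12C[C@H](OC)C(=O)C=C1O[C@H](c3ccc(OC)c(OC)c3)[C@@H]2C | intermediate
10 | (2S,3R,3aS,5S)-3a-allyl-2-(3,4-dimethoxyphenyl)-5-methoxy-3-methyl-2,3,3a,4,5,6-hexahydro-1-benzofuran-6-ol (both carbinol epimers; this centre is left open because it is destroyed; not isolated) | C=CC[C@@]12C[C@H](OC)C(O)C=C1O[C@H](c3ccc(OC)c(OC)c3)[C@@H]2C | intermediate
11 | (4S,6S)-6-allyl-6-[(1S,2R)-1-(3,4-dimethoxyphenyl)-1-hydroxypropan-2-yl]-4-methoxycyclohex-2-en-1-one | C=CC[C@@]1([C@@H](C)[C@H](O)c2ccc(OC)c(OC)c2)C[C@H](OC)C=CC1=O | target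

**Step count**

Total: 5 steps. Longest linear sequence: 5 steps (from 1 and 2).

**Steps most likely to fail**

Step 1 (the proposed new method). Three processes may defeat it:
- The phenoxonium ion may be intercepted at an ortho carbon (followed by ring closure to a dihydrobenzofuran) or by water or acetate before the alkene arrives.
- The alkene may be oxidised directly.
- The chiral iodane may fail to tell apart the two faces and the two arms of the ring, so that C6 forms without control.

The fallback uses only known chemistry and replaces the open-chain water capture by the ring-closing acid-promoted condensation of a quinone monoketal with a propenylarene. It sets out from 2 and comes back to the route at 7. Photocatalytic E-to-Z isomerisation of 2 (fac-Ir(ppy)3, blue light, MeCN) would give (Z)-1,2-dimethoxy-4-(prop-1-en-1-yl)benzene F1. Separately, commercial 3,4-dimethoxyphenol would be O-allylated (allyl bromide, K2CO3, acetone) to 4-(allyloxy)-1,2-dimethoxybenzene F2. Claisen rearrangement (N,N-diethylaniline, 190 °C) should give 2-allyl-4,5-dimethoxyphenol F3, and PhI(OAc)2 in MeOH should give the quinone monoketal 2-allyl-4,4,5-trimethoxycyclohexa-2,5-dien-1-one F4. Treating F4 with F1 and SnCl4 (CH2Cl2, −78 to −30 °C, aqueous work-up) forms the cation. The alkene β-carbon bonds to the allyl-bearing ring carbon, and the ring carbonyl oxygen closes the tetrahydrofuran onto the benzylic cation with retention of the Z geometry. Loss of the second O-methyl group then gives racemic 7, that is 7 together with its enantiomer ent-7 F5. Preparative chromatography on a chiral stationary phase would deliver 7, which enters step 4.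

Step 4. Hydride transfer to C5 may be too slow, because this carbon is neopentylic and belongs to a cross-conjugated, donor-substituted enone. 1,2-Reduction of the C3 carbonyl or slow attack on the terminal alkene could then take over. The fallback reverses the order of reduction and dehydrogenation. It sets out from 5 and comes back at 9. In 5 the methoxy enone is an ordinary enone, and the same copper hydride conditions should give (2S,3R,3aS,5S,7aS)-3a-allyl-2-(3,4-dimethoxyphenyl)-5-methoxy-3-methylhexahydro-1-benzofuran-6(2H)-one F6. Kinetic enolisation away from the methoxy-bearing carbon (LiN(i-Pr)2 with TMSCl present, THF, −78 °C) should give the trimethylsilyl enol ether F7 with the double bond toward C2. Pd(OAc)2 in MeCN, followed by the same t-BuOK equilibration, should then give 9.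

Step 3. The palladium enolate may expel the β-alkoxide (reopening the tetrahydrofuran ring) instead of undergoing β-hydride elimination, or divalent palladium may engage the terminal alkene. The fallback avoids palladium and uses a selenoxide elimination. It sets out from 6 and comes back at 7. PhSeCl (1.0 equiv, CH2Cl2, −78 °C) should convert 6 into the α-selanyl ketone (2S,3R,3aR,7aR)-3a-allyl-2-(3,4-dimethoxyphenyl)-5-methoxy-3-methyl-7-(phenylselanyl)-3,3a,7,7a-tetrahydro-1-benzofuran-6(2H)-one F8. H2O2 with pyridine (CH2Cl2, 0 °C) should give the selenoxide F9, which undergoes syn elimination toward its only β-hydrogen, H–C1, to give 7.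

**Further compounds**

F1 | step 1 | (Z)-1,2-dimethoxy-4-(prop-1-en-1-yl)benzene | C/C=C\c1ccc(OC)c(OC)c1
F2 | step 1 | 4-(allyloxy)-1,2-dimethoxybenzene | C=CCOc1ccc(OC)c(OC)c1
F3 | step 1 | 2-allyl-4,5-dimethoxyphenol | C=CCc1cc(OC)c(OC)cc1O
F4 | step 1 | 2-allyl-4,4,5-trimethoxycyclohexa-2,5-dien-1-one | C=CCC1=CC(OC)(OC)C(OC)=CC1=O
F5 | step 1 | (2R,3S,3aS)-3a-allyl-2-(3,4-dimethoxyphenyl)-5-methoxy-3-methyl-3,3a-dihydro-1-benzofuran-6(2H)-one (ent-7) | C=CC[C@]12C=C(OC)C(=O)C=C1O[C@@H](c3ccc(OC)c(OC)c3)[C@H]2C
F6 | step 4 | (2S,3R,3aS,5S,7aS)-3a-allyl-2-(3,4-dimethoxyphenyl)-5-methoxy-3-methylhexahydro-1-benzofuran-6(2H)-one | C=CC[C@@]12C[C@H](OC)C(=O)C[C@@H]1O[C@H](c3ccc(OC)c(OC)c3)[C@@H]2C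
F7 | step 4 | {[(2S,3R,3aS,5S,7aS)-3a-allyl-2-(3,4-dimethoxyphenyl)-5-methoxy-3-methyl-2,3,3a,4,5,7a-hexahydro-1-benzofuran-6-yl]oxy}trimethylsilane | C=CC[C@@]12C[C@H](OC)C(O[Si](C)(C)C)=C[C@@H]1O[C@H](c3ccc(OC)c(OC)c3)[C@@H]2C
F8 | step 3 | (2S,3R,3aR,7aR)-3a-allyl-2-(3,4-dimethoxyphenyl)-5-methoxy-3-methyl-7-(phenylselanyl)-3,3a,7,7a-tetrahydro-1-benzofuran-6(2H)-one (C7 configuration open) | C=CC[C@@]12C=C(OC)C(=O)C([Se]c3ccccc3)[C@@H]1O[C@H](c4ccc(OC)c(OC)c4)[C@@H]2C
F9 | step 3 | selenoxide of F8, 7-(benzeneseleninyl) ketone | C=CC[C@@]12C=C(OC)C(=O)C([Se](=O)c3ccccc3)[C@@H]1O[C@H](c4ccc(OC)c(OC)c4)[C@@H]2C
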